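**Retrosynthetic overview**

- The target is traced back through O-demethylation and a bromination para to the ether oxygen of ring B to a 2-bromophenyl ether of the ring-A phenol.
- The strategy rests on ring B (the 2,4-dibromophenoxy ring): its ether oxygen on C1' and a bromine on C2' sit on adjacent carbons. That is the pattern left when an oxygen nucleophile and a bromine electrophile add across the triple bond of benzyne, so the O–C1' and C2'–Br bonds are cut together. The C4' bromine is para to the oxygen and is added afterwards.
- The ring-A partner, 2,4-dibromo-3-chloro-6-methoxyphenol, comes from 5-amino-2-methoxyphenol by dibromination at the two carbons flanking nitrogen and Sandmeyer chlorination.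
- No ring is formed in the route: ring A is bought as the aminophenol and is fully substituted first, and ring B is bought as the benzyne precursor and joined to it in the key step.

Key step: step 3

Remark: the target has no stereocentre or other stereogenic element, so it is achiral and no stereocontrol is needed anywhere in the route.

**Route**

Step 1
Reactants: 1 5-amino-2-methoxyphenol
Product: 2 3-amino-2,4-dibromo-6-methoxyphenol
Conditions: NBS (2.05 equiv), MeCN, −10 → 0 °C
Reagents that add atoms: N-bromosuccinimide, O=C1CCC(=O)N1Br
Why: Electrophilic aromatic bromination: the two carbons flanking the amino group are also para and ortho to the hydroxyl, whereas the third free carbon is meta to both donors and the position para to nitrogen carries the methoxy group, so two equivalents of NBS should brominate only the two carbons next to nitrogen.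

Step 2
Reactants: 2 3-amino-2,4-dibromo-6-methoxyphenol
Product: 4 2,4-dibromo-3-chloro-6-methoxyphenol, via 2,6-dibromo-3-hydroxy-4-methoxybenzenediazonium hydrogensulfate 3 (not isolated)
Conditions: NaNO2, H2SO4, AcOH, 0–10 °C; then CuCl, conc. HCl, 0 → 60 °C
Reagents that add atoms: copper(I) chloride, Cl[Cu]; hydrochloric acid, Cl
Why: Sandmeyer reaction: nitrosylsulfuric acid diazotises the doubly ortho-brominated amine, the hydroxyl is meta to the diazonium group (no quinone diazide) and the phenol has no free ortho or para carbon for azo coupling, and copper(I) chloride then replaces N2 by chlorine through the aryl radical.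

Step 3
Reactants: 4 2,4-dibromo-3-chloro-6-methoxyphenol; 5 2-(trimethylsilyl)phenyl trifluoromethanesulfonate; 6 1,2-dibromotetrachloroethane
Product: 10 2-bromophenyl 2,4-dibromo-3-chloro-6-methoxyphenyl ether, via cesium 2,4-dibromo-3-chloro-6-methoxyphenoxide 7 (not isolated), via benzyne 8 (not isolated), via 2-(2,4-dibromo-3-chloro-6-methoxyphenoxy)phenylcesium 9 (not isolated)
Conditions: CsOH·H2O (1.0 equiv), MeOH, then evaporation and PhMe azeotrope to dryness; 6 (3 equiv), CsF (3 equiv), 18-crown-6, THF, rt, slow addition of 5 (1.5 equiv)
Reagents that add atoms: none
Why: Proposed new method: fluoride attacks silicon of 5 and triflate leaves to give benzyne 8, the oxygen of phenoxide 7 adds to the strained triple bond, and the 2-aryloxyphenyl anion 9 takes bromine from 6 by halophilic attack, the remaining BrCl2C–CCl2 anion losing bromide to give tetrachloroethene, so the O–C1' and C2'–Br bonds form in one operation. The closest known reaction types are the fluoride-induced O-arylation of phenols by 2-silylaryl triflates and aryne 1,2-difunctionalisations in which the aryl anion formed by nucleophile addition is quenched by a halogen donor such as a polyhaloalkane. No ring is closed and no stereocentre is formed. The step needs bromination of 9 to outrun protonation, which is secured by the preformed, dried cesium phenoxide (no O–H present), an ether solvent without acidic protons and an excess of 6 kept in the flask while 5 is added slowly; benzyne is symmetric, so no regiochemistry arises, and if 9 takes bromine from C2 of ring A instead, the ring-A anion so formed should be rebrominated by 6 to the same product. Phenoxide 7 can react only at oxygen and cannot be C-brominated by 6, because every carbon ortho and para to its oxygen is substituted, and with no transition metal present the three ring-A halogens should survive.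

Step 4
Reactants: 10 2-bromophenyl 2,4-dibromo-3-chloro-6-methoxyphenyl ether
Product: 11 2,4-dibromophenyl 2,4-dibromo-3-chloro-6-methoxyphenyl ether
Conditions: Br2 (1.05 equiv), AcOH, rt
Reagents that add atoms: bromine, BrBr
Why: Electrophilic aromatic bromination: on ring B the aryloxy oxygen directs para, as in the bromination of 2-bromoanisole to 2,4-dibromoanisole, while the only C–H of ring A sits on a ring carrying three halogens and is hemmed in by methoxy and bromine, so one equivalent of bromine should enter C4' alone.

Step 5
Reactants: 11 2,4-dibromophenyl 2,4-dibromo-3-chloro-6-methoxyphenyl ether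
Product: 12 3,5-dibromo-4-chloro-2-(2,4-dibromophenoxy)phenol
Conditions: BBr3 (3 equiv), CH2Cl2, −78 °C → rt; then H2O
Reagents that add atoms: none
Why: Boron tribromide cleavage of an aryl methyl ether: the Lewis acid binds the methoxy oxygen and bromide removes the methyl group as bromomethane, while the diaryl ether and the five carbon–halogen bonds are inert to the reagent.

**Compound list**

1 | 5-amino-2-methoxyphenol | COc1ccc(N)cc1O | starting material
2 | 3-amino-2,4-dibromo-6-methoxyphenol | COc1cc(Br)c(N)c(Br)c1O | intermediate
3 | 2,6-dibromo-3-hydroxy-4-methoxybenzenediazonium hydrogensulfate | COc1cc(Br)c([N+]#N)c(Br)c1O.OS(=O)(=O)[O-] | intermediate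
4 | 2,4-dibromo-3-chloro-6-methoxyphenol | COc1cc(Br)c(Cl)c(Br)c1O | intermediate
5 | 2-(trimethylsilyl)phenyl trifluoromethanesulfonate | C[Si](C)(C)c1ccccc1OS(=O)(=O)C(F)(F)F | starting material
6 | 1,2-dibromotetrachloroethane | ClC(Cl)(Br)C(Cl)(Cl)Br | starting material
7 | cesium 2,4-dibromo-3-chloro-6-methoxyphenoxide | COc1cc(Br)c(Cl)c(Br)c1[O-].[Cs+] | intermediate
8 | benzyne | C1#CC=CC=C1 | intermediate
9 | 2-(2,4-dibromo-3-chloro-6-methoxyphenoxy)phenylcesium | COc1cc(Br)c(Cl)c(Br)c1Oc1cccc[c-]1.[Cs+] | intermediate
10 | 2-bromophenyl 2,4-dibromo-3-chloro-6-methoxyphenyl ether | COc1cc(Br)c(Cl)c(Br)c1Oc1ccccc1Br | intermediate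
11 | 2,4-dibromophenyl 2,4-dibromo-3-chloro-6-methoxyphenyl ether | COc1cc(Br)c(Cl)c(Br)c1Oc1ccc(Br)cc1Br | intermediate
12 | 3,5-dibromo-4-chloro-2-(2,4-dibromophenoxy)phenol | Oc1cc(Br)c(Cl)c(Br)c1Oc1ccc(Br)cc1Br | target

Total step count: 5
Longest linear sequence: 5 steps (1 → 2 → 4 → 10 → 11 → 12)

**Steps most likely to fail**

1. Step 3. Protonation of the aryl anion may outrun bromine transfer and leave the ring-B carbon next to oxygen unbrominated. The bromide set free may also consume benzyne, and the hindered, weakly basic phenoxide may add too slowly. The fallback uses known chemistry, sets out from 4 and comes back at 10. Phenol 4 is arylated by nucleophilic aromatic substitution on 1-fluoro-2-nitrobenzene (K2CO3, DMF, 90 °C) to give 2,4-dibromo-3-chloro-6-methoxyphenyl 2-nitrophenyl ether F1. The nitro group is reduced with iron in AcOH/EtOH at 70 °C, conditions that leave aryl halides alone, to give 2-(2,4-dibromo-3-chloro-6-methoxyphenoxy)aniline F2. Diazotisation with NaNO2 in aqueous HBr/AcOH at 0 °C gives 2-(2,4-dibromo-3-chloro-6-methoxyphenoxy)benzenediazonium bromide F3, which is not isolated and is converted by CuBr/HBr at 60 °C (Sandmeyer bromination) into 10.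

2. Step 2. Diazotisation of the doubly ortho-substituted amine may be incomplete. Chloride may also exchange with a bromine ortho to the diazonium group, and the electron-rich phenol may be oxidised or reduced (loss of N2 with gain of H). The fallback reverses the order of halogenation, sets out from 1 and comes back at 4. The unhindered amine 1 is diazotised (NaNO2, aq. HCl, 0 °C) to 3-hydroxy-4-methoxybenzenediazonium chloride F4, which is not isolated and is treated with CuCl/HCl to give 5-chloro-2-methoxyphenol F5. Dibromination of this phenol (Br2, 2.1 equiv, AcOH, rt) should go para and ortho to the hydroxyl, the stronger donor, that is at the two carbons flanking chlorine, to give 4.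

3. Step 4. Site selectivity may be lost, with bromine entering ortho to the oxygen on ring B or at the lone C–H of ring A, or a second bromine may add. The fallback brings in ring B with both bromines already in place, sets out from 4 and comes back at 11. Phenol 4 is O-arylated with bis(2,4-dibromophenyl)iodonium chloride (NaOH, H2O/dioxane, 80 °C), a metal-free aryl transfer from a symmetric diaryliodonium salt, giving 11 directly. This fallback passes through no new compound (F0) and skips steps 3 and 4.

**Further compounds**

F1 | step 3 | 2,4-dibromo-3-chloro-6-methoxyphenyl 2-nitrophenyl ether | COc1cc(Br)c(Cl)c(Br)c1Oc1ccccc1[N+](=O)[O-]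
F2 | step 3 | 2-(2,4-dibromo-3-chloro-6-methoxyphenoxy)aniline | COc1cc(Br)c(Cl)c(Br)c1Oc1ccccc1N
F3 | step 3 | 2-(2,4-dibromo-3-chloro-6-methoxyphenoxy)benzenediazonium bromide | COc1cc(Br)c(Cl)c(Br)c1Oc1ccccc1[N+]#N.[Br-]
F4 | step 2 | 3-hydroxy-4-methoxybenzenediazonium chloride | COc1ccc([N+]#N)cc1O.[Cl-]
F5 | step 2 | 5-chloro-2-methoxyphenol | COc1ccc(Cl)cc1O
F0 | step 4 | none | none
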